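**Strategy.** The depside is cut at its aryl ester into a ring A acid and a ring B phenol, and both halves are drawn from one arene, 3-heptyl-5-methoxyphenol. That arene is assembled in a single thermal operation from 3-heptylcyclobut-2-en-1-one and methoxyacetylene. The alkyne is spliced between the carbonyl carbon and C2 of the four-membered ketone, which creates C2'–C3' and C4'–C5' and closes ring A at C1'–C2'. The step exploits the mutually meta array of ring A (C2'–OH, C4'–OMe, C6'–heptyl) and delivers the two oxygens already differentiated. The precursor is a simple 3-alkylcyclobutenone made from 1-nonyne and dichloroketene.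

Key step: step 4

Remark: primed locants denote ring A (the acyl ring, C1' carrying the ester carbonyl) and unprimed locants ring B (C1 carrying the free carboxyl); the target is achiral, so no stereocentre has to be set.

**Step 1**
Reactants: 1 1-nonyne; 2 trichloroacetyl chloride
Product: 4 4,4-dichloro-3-heptylcyclobut-2-en-1-one, via dichloroketene 3 (not isolated)
Conditions: Zn(Cu) couple, Et2O/DME, rt (slow addition of 2)
Reagents that add atoms: none
Why: Zinc reduces 2 to dichloroketene 3, which undergoes the established thermal (2+2) cycloaddition with the terminal alkyne, the unsubstituted alkyne carbon bonding to the ketene carbonyl carbon so that the heptyl group sits at C3 next to the CCl2 carbon.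

**Step 2**
Reactants: 4 4,4-dichloro-3-heptylcyclobut-2-en-1-one
Product: 5 3-heptylcyclobut-2-en-1-one
Conditions: Zn dust, AcOH, TMEDA, EtOH, 0 °C → rt
Reagents that add atoms: none
Why: Reductive dehalogenation of an alpha,alpha-dichloroketone by zinc proceeds through zinc enolates, and the amine-buffered acetic acid protonates them without opening or isomerising the strained enone.

**Step 3**
Reactants: 6 chloroacetaldehyde dimethyl acetal (2-chloro-1,1-dimethoxyethane)
Product: 9 methoxyacetylene, via 2-chlorovinyl methyl ether 7 (not isolated), via sodium methoxyacetylide 8 (not isolated)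
Conditions: NaNH2 (3 equiv), liquid NH3, −33 °C; evaporate NH3; cold aq NaCl, then distil the volatile alkyne into cold toluene
Reagents that add atoms: none
Why: Sodium amide effects two successive beta-eliminations, first of methanol to 7 and then of hydrogen chloride, the acetylide 8 being the sink that is protonated on aqueous quench (standard dehydrohalogenative synthesis of 1-alkoxyalkynes).

**Step 4**
Reactants: 5 3-heptylcyclobut-2-en-1-one; 9 methoxyacetylene
Product: 14 3-heptyl-5-methoxyphenol, via vinylketene 10 (not isolated), via alkenylcyclobutenone 11 (not isolated), via dienylketene 12 (not isolated), via cyclohexadienone 13 (not isolated)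
Conditions: 9 (2–3 equiv), toluene, sealed tube, 80 °C then 110 °C; crude product stirred with KOH, MeOH, rt
Reagents that add atoms: none
Why: Danheiser benzannulation, a known pericyclic cascade of 3-alkylcyclobutenones with alkoxyacetylenes: thermal four-electron conrotatory opening of 5 gives vinylketene 10, whose ketene C=C bond undergoes a (2+2) cycloaddition with 9 to give 11, forming C2'–C3' and C4'–C5'. A second, reversible four-electron opening gives dienylketene 12, and the isomer with the alkenyl group turned toward the ketene closes six-membered ring A by a thermal disrotatory six-electron electrocyclisation between the ketene carbon (C2') and the terminal methylene (C1'); tautomerisation of 13 then gives the phenol. No stereocentre is formed. The only selectivity needed is the orientation of the (2+2) step, and it is secured by the polarisation of the ynol ether: its unsubstituted carbon is the nucleophilic terminus and bonds to the electrophilic ketene carbonyl carbon, so the oxygen-bearing alkyne carbon becomes C4' and hydroxyl, methoxy and heptyl come out mutually meta. The brief KOH/MeOH treatment returns any phenol that has been acylated by the vinylketene.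

**Step 5**
Reactants: 14 3-heptyl-5-methoxyphenol
Product: 16 6-heptyl-2-hydroxy-4-methoxybenzaldehyde, via salicyl alcohol 15 (not isolated)
Conditions: MgCl2, Et3N, (CH2O)n, MeCN, reflux; aq HCl work-up
Reagents that add atoms: paraformaldehyde (as formaldehyde), C=O
Why: In this Casnati–Skattebøl ortho-formylation the magnesium phenoxide delivers formaldehyde only ortho to the phenol oxygen, the salicyl alcohol 15 is oxidised in situ by hydride transfer to a second formaldehyde, and C1' (para to the methoxy group) is expected to be preferred over C3', which lies between two oxygen substituents.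

**Step 6**
Reactants: 16 6-heptyl-2-hydroxy-4-methoxybenzaldehyde
Product: 17 2-(benzyloxy)-6-heptyl-4-methoxybenzaldehyde
Conditions: BnBr, K2CO3, DMF, 60 °C
Reagents that add atoms: benzyl bromide, BrCc1ccccc1
Why: Williamson etherification of the chelated phenol in a dipolar aprotic solvent masks C2'–OH for the oxidation and the coupling with a group that hydrogenolysis removes at the end.

**Step 7**
Reactants: 17 2-(benzyloxy)-6-heptyl-4-methoxybenzaldehyde
Product: 18 2-(benzyloxy)-6-heptyl-4-methoxybenzoic acid
Conditions: NaClO2, NaH2PO4, 2-methyl-2-butene, t-BuOH/H2O, rt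
Reagents that add atoms: sodium chlorite, [Na+].[O-]Cl=O
Why: Pinnick oxidation converts the hindered, electron-rich aryl aldehyde into the acid under buffered conditions, the alkene scavenger intercepting hypochlorous acid before it can chlorinate the ring.

**Step 8**
Reactants: 16 6-heptyl-2-hydroxy-4-methoxybenzaldehyde
Product: 19 6-heptyl-2,4-dihydroxybenzaldehyde
Conditions: BBr3 (3 equiv), CH2Cl2, −78 °C → rt; H2O
Reagents that add atoms: none
Why: Boron tribromide cleaves the aryl methyl ether by bromide attack on the O-methyl group of the borane complex (Lewis-acid dealkylation); the aldehyde is held as a chelated borate and the resorcinol aldehyde is released on hydrolysis.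

**Step 9**
Reactants: 18 2-(benzyloxy)-6-heptyl-4-methoxybenzoic acid; 19 6-heptyl-2,4-dihydroxybenzaldehyde
Product: 21 4-formyl-3-heptyl-5-hydroxyphenyl 2-(benzyloxy)-6-heptyl-4-methoxybenzoate, via mixed trifluoroacetic anhydride 20 (not isolated)
Conditions: (CF3CO)2O, toluene, rt
Reagents that add atoms: none
Why: In this mixed-anhydride esterification trifluoroacetic anhydride activates the 2,6-disubstituted, electron-rich acid as 20 (in equilibrium with its acylium ion), which acylates the more nucleophilic C4 hydroxyl of 19 because the C2 hydroxyl is tied up in a hydrogen bond to the neighbouring formyl group.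

**Step 10**
Reactants: 21 4-formyl-3-heptyl-5-hydroxyphenyl 2-(benzyloxy)-6-heptyl-4-methoxybenzoate
Product: 22 4-{[2-(benzyloxy)-6-heptyl-4-methoxybenzoyl]oxy}-6-heptyl-2-hydroxybenzoic acid
Conditions: NaClO2, NaH2PO4, 2-methyl-2-butene (excess), t-BuOH/THF/H2O, 0 °C → rt
Reagents that add atoms: sodium chlorite, [Na+].[O-]Cl=O
Why: Pinnick oxidation takes the formyl group of ring B to the carboxylic acid at buffered pH, where the hindered aryl ester and the benzyl ether are stable and the scavenger protects the phenolic ring, itself deactivated by the acyloxy and carbonyl groups, from chlorination.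

**Step 11**
Reactants: 22 4-{[2-(benzyloxy)-6-heptyl-4-methoxybenzoyl]oxy}-6-heptyl-2-hydroxybenzoic acid
Product: 23 6-heptyl-4-[(6-heptyl-2-hydroxy-4-methoxybenzoyl)oxy]-2-hydroxybenzoic acid
Conditions: H2 (1 atm), Pd/C, EtOAc, rt
Reagents that add atoms: none
Why: Hydrogenolysis over Pd/C cleaves only the benzylic C–O bond and leaves the aryl ester, the free acid and the aromatic rings untouched under neutral conditions at room temperature.

**Compound list**

1 | 1-nonyne | C#CCCCCCCC | starting material
2 | trichloroacetyl chloride | O=C(Cl)C(Cl)(Cl)Cl | starting material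
3 | dichloroketene | O=C=C(Cl)Cl | intermediate (not isolated)
4 | 4,4-dichloro-3-heptylcyclobut-2-en-1-one | CCCCCCCC1=CC(=O)C1(Cl)Cl | intermediate
5 | 3-heptylcyclobut-2-en-1-one | CCCCCCCC1=CC(=O)C1 | intermediate
6 | chloroacetaldehyde dimethyl acetal (2-chloro-1,1-dimethoxyethane) | COC(CCl)OC | starting material
7 | 2-chlorovinyl methyl ether (1-chloro-2-methoxyethene, E/Z mixture) | COC=CCl | intermediate (not isolated)
8 | sodium methoxyacetylide | [Na+].[C-]#COC | intermediate (not isolated)
9 | methoxyacetylene | C#COC | intermediate
10 | 3-methylidenedec-1-en-1-one (vinylketene) | CCCCCCCC(=C)C=C=O | intermediate (not isolated)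
11 | 3-methoxy-4-(non-1-en-2-yl)cyclobut-2-en-1-one (racemic) | CCCCCCCC(=C)C1C(OC)=CC1=O | intermediate (not isolated)
12 | (3E)-3-methoxy-5-methylidenedodeca-1,3-dien-1-one (dienylketene) | O=C=C/C(OC)=C\C(=C)CCCCCCC | intermediate (not isolated)
13 | 5-heptyl-3-methoxycyclohexa-2,4-dien-1-one | CCCCCCCC1=CC(OC)=CC(=O)C1 | intermediate (not isolated)
14 | 3-heptyl-5-methoxyphenol | CCCCCCCc1cc(O)cc(OC)c1 | intermediate
15 | 3-heptyl-2-(hydroxymethyl)-5-methoxyphenol (present as its magnesium salt) | CCCCCCCc1cc(OC)cc(O)c1CO | intermediate (not isolated)
16 | 6-heptyl-2-hydroxy-4-methoxybenzaldehyde | CCCCCCCc1cc(OC)cc(O)c1C=O | intermediate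
17 | 2-(benzyloxy)-6-heptyl-4-methoxybenzaldehyde | CCCCCCCc1cc(OC)cc(OCc2ccccc2)c1C=O | intermediate
18 | 2-(benzyloxy)-6-heptyl-4-methoxybenzoic acid | CCCCCCCc1cc(OC)cc(OCc2ccccc2)c1C(=O)O | intermediate
19 | 6-heptyl-2,4-dihydroxybenzaldehyde | CCCCCCCc1cc(O)cc(O)c1C=O | intermediate
20 | 2-(benzyloxy)-6-heptyl-4-methoxybenzoic trifluoroacetic anhydride | CCCCCCCc1cc(OC)cc(OCc2ccccc2)c1C(=O)OC(=O)C(F)(F)F | intermediate (not isolated)
21 | 4-formyl-3-heptyl-5-hydroxyphenyl 2-(benzyloxy)-6-heptyl-4-methoxybenzoate | CCCCCCCc1cc(OC(=O)c2c(OCc3ccccc3)cc(OC)cc2CCCCCCC)cc(O)c1C=O | intermediate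
22 | 4-{[2-(benzyloxy)-6-heptyl-4-methoxybenzoyl]oxy}-6-heptyl-2-hydroxybenzoic acid | CCCCCCCc1cc(OC(=O)c2c(OCc3ccccc3)cc(OC)cc2CCCCCCC)cc(O)c1C(=O)O | intermediate
23 | 6-heptyl-4-[(6-heptyl-2-hydroxy-4-methoxybenzoyl)oxy]-2-hydroxybenzoic acid | CCCCCCCc1cc(OC(=O)c2c(O)cc(OC)cc2CCCCCCC)cc(O)c1C(=O)O | target

**Totals**

Total step count: 11.
Longest linear sequence: 9 steps (steps 1, 2, 4, 5, 6, 7, 9, 10, 11).

**Steps most likely to fail**

1. Step 4. The low-boiling ynol ether may escape or polymerise, and the vinylketene may react with itself, before the cycloaddition takes place; the product phenol may also be consumed by acylation. The fallback sets out from 1 and comes back at 14, building the arene by a Michael–Claisen resorcylate synthesis. Lithiation of 1 (n-BuLi, THF, −78 °C) and acylation with N-methoxy-N-methylacetamide should give undec-3-yn-2-one F1. Conjugate addition of dimethyl malonate (NaOMe, MeOH, reflux) should give the adduct dimethyl 2-(2-oxoundec-3-en-4-yl)propanedioate F2, which is not isolated and should close by intramolecular Claisen condensation and enolisation to methyl 6-heptyl-2,4-dihydroxybenzoate F3. Methylation of the non-chelated C4 hydroxyl (MeI, 1 equiv, K2CO3, acetone) should give methyl 6-heptyl-2-hydroxy-4-methoxybenzoate F4. Saponification (KOH, aqueous DMSO, heat) to 6-heptyl-2-hydroxy-4-methoxybenzoic acid F5, which is not isolated, followed by acidification and warming, should bring about protodecarboxylation and return 14.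

2. Step 5. Formylation may be divided between the two positions ortho to the hydroxyl (C1' and C3'), which would waste material and complicate separation for both halves. The fallback sets out from 14 and comes back at 19 and, one step later, at 16. Demethylation (BBr3, CH2Cl2) should give the symmetrical 5-heptylbenzene-1,3-diol F6. Vilsmeier–Haack formylation (POCl3, DMF, 0 °C → rt) should attack the position ortho to one hydroxyl and para to the other, and aqueous hydrolysis of the iminium salt [(6-heptyl-2,4-dihydroxyphenyl)methylidene]dimethylammonium chloride F7, which is not isolated, should give 19. Methylation of the non-chelated C4 hydroxyl of 19 (MeI, 1 equiv, K2CO3, acetone) should then give 16. Step 8 is not needed in this variant.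

3. Step 10. Hypochlorous acid or chlorine dioxide may chlorinate or degrade the electron-rich rings and the free phenol, or the hydrogen-bonded aldehyde may oxidise so slowly that ester cleavage competes. The fallback sets out from 21 and comes back at 23, masking the phenol before the oxidation. Benzylation of the C2 hydroxyl (BnBr, K2CO3, DMF, rt; the hindered aroyl ester should resist the phenoxide) should give 3-(benzyloxy)-4-formyl-5-heptylphenyl 2-(benzyloxy)-6-heptyl-4-methoxybenzoate F8. Pinnick oxidation of this phenol-free aldehyde should give 2-(benzyloxy)-4-{[2-(benzyloxy)-6-heptyl-4-methoxybenzoyl]oxy}-6-heptylbenzoic acid F9. Hydrogenolysis of both benzyl ethers (H2, Pd/C, EtOAc) should then give 23.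

**Further compounds**

F1 | step 4 | undec-3-yn-2-one | CCCCCCCC#CC(C)=O
F2 | step 4 | dimethyl 2-(2-oxoundec-3-en-4-yl)propanedioate (not isolated) | CCCCCCCC(=CC(C)=O)C(C(=O)OC)C(=O)OC
F3 | step 4 | methyl 6-heptyl-2,4-dihydroxybenzoate | CCCCCCCc1cc(O)cc(O)c1C(=O)OC
F4 | step 4 | methyl 6-heptyl-2-hydroxy-4-methoxybenzoate | CCCCCCCc1cc(OC)cc(O)c1C(=O)OC
F5 | step 4 | 6-heptyl-2-hydroxy-4-methoxybenzoic acid (not isolated) | CCCCCCCc1cc(OC)cc(O)c1C(=O)O
F6 | step 5 | 5-heptylbenzene-1,3-diol | CCCCCCCc1cc(O)cc(O)c1
F7 | step 5 | [(6-heptyl-2,4-dihydroxyphenyl)methylidene]dimethylammonium chloride (not isolated) | CCCCCCCc1cc(O)cc(O)c1C=[N+](C)C.[Cl-]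
F8 | step 10 | 3-(benzyloxy)-4-formyl-5-heptylphenyl 2-(benzyloxy)-6-heptyl-4-methoxybenzoate | CCCCCCCc1cc(OC(=O)c2c(OCc3ccccc3)cc(OC)cc2CCCCCCC)cc(OCc2ccccc2)c1C=O
F9 | step 10 | 2-(benzyloxy)-4-{[2-(benzyloxy)-6-heptyl-4-methoxybenzoyl]oxy}-6-heptylbenzoic acid | CCCCCCCc1cc(OC(=O)c2c(OCc3ccccc3)cc(OC)cc2CCCCCCC)cc(OCc2ccccc2)c1C(=O)O
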